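The eight-membered carbocycle (C1–C8) and the γ-lactone (O–C3–C4–C5–C9) are made together by inserting a two-carbon acyloxyketene unit (C2=C3) into the C1–C4 bond of a 2-isobutyrylcyclohexanone. Two features are exploited: the C9–O ester between C5 and C3 acts as the tether, and C1, lying between the C2 and isobutyryl carbonyls, can leave as a β-diketonate. C1 adds to C2, C3 adds to the ring ketone C4, and strain release in the resulting cyclobutanolate enlarges the six-membered ring by two carbons. The precursor is a cyclohexanone that already carries C5, C7, C8 and all side chains.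

Key step: step 14

Numbering (target atoms, used for every intermediate): C1 = CH bearing the isobutyryl group; C2 = adjacent ring ketone; C3 = O-bearing quaternary carbon (prenyl); C4 = ketone of the lactone ring; C5 = quaternary carbon (prenyl, C9); C6 = CH2; C7 = CH(prenyl); C8 = quaternary carbon (CH3, oxygenated side chain); C9 = lactone C=O. Prenyl = 3-methylbut-2-en-1-yl.

Assumptions:
- C1 is an epimerisable β-diketone centre; the configuration of the target (isobutyryl anti to the C8 side chain) is taken to be the thermodynamic one and is reached by equilibration.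
- C3 of the hydroxy ester is used racemic, because this centre becomes planar in step 14.
- 5-Methylhex-4-enal is taken as a purchasable aldehyde.

Step 1
Reactants: 1 5-methylhex-4-enal; 2 but-3-en-2-one
Product: 4 (R)-4-prenylcyclohex-2-en-1-one, via keto aldehyde 3 (not isolated)
Conditions: (R)-2-(methoxydiphenylmethyl)pyrrolidine (5 mol%), ethyl 3,4-dihydroxybenzoate (20 mol%), neat, 4 °C; then KOH, n-Bu4NOH (cat.), THF/Et2O/H2O, reflux
Reagents that add atoms: none
Why: Enamine-catalysed Michael addition of the aldehyde to the vinyl ketone followed by intramolecular aldol condensation (Robinson-type annulation); the diarylmethyl group of the R catalyst shields one face of the E-enamine and should set C7 as R (the S catalyst would give the enantiomer).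

Step 2
Reactants: 4 (R)-4-prenylcyclohex-2-en-1-one
Product: 5 trans-3-methyl-4-prenyl-1-(trimethylsilyloxy)cyclohex-1-ene
Conditions: Me2CuLi, TMSCl, THF, −78 °C; Et3N quench
Reagents that add atoms: lithium dimethylcuprate [Li+].C[Cu-]C; chlorotrimethylsilane C[Si](C)(C)Cl
Why: Gilman cuprate 1,4-addition with in-situ silyl trapping gives the regiodefined enol ether; the new methyl-bearing centre (anti to the prenyl group) is erased in step 3.

Step 3
Reactants: 5 trans-3-methyl-4-prenyl-1-(trimethylsilyloxy)cyclohex-1-ene
Product: 6 (R)-3-methyl-4-prenylcyclohex-2-en-1-one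
Conditions: Pd(OAc)2 (10 mol%), O2 (1 atm), DMSO, 25 °C
Reagents that add atoms: none
Why: Saegusa–Ito dehydrogenation of the silyl enol ether places the enone double bond between C1 and C8 only, and the γ-stereocentre C7 is not touched.

Step 4
Reactants: 7 methyl (E)-but-2-enoate
Product: 8 1-(tert-butyldimethylsilyloxy)-1-methoxybuta-1,3-diene
Conditions: LDA, DMPU, THF, −78 °C; then TBSCl
Reagents that add atoms: tert-butyldimethylsilyl chloride CC(C)(C)[Si](C)(C)Cl
Why: γ-Deprotonation of the crotonate and O-silylation of the dienolate gives the vinylogous ketene acetal (standard preparation of silyl dienolates).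

Step 5
Reactants: 6 (R)-3-methyl-4-prenylcyclohex-2-en-1-one; 8 1-(tert-butyldimethylsilyloxy)-1-methoxybuta-1,3-diene
Product: 9 2-(1-hydroxy-2-methylpropyl)-3-[(E)-4-methoxy-4-oxobut-2-en-1-yl]-3-methyl-4-prenylcyclohexan-1-one (butenoate chain on C8 trans to the C7 prenyl; epimers at C1 and at the carbinol carbon)
Conditions: TiCl4 (1.1 equiv), CH2Cl2, −78 °C; then i-PrCHO, −78 → −40 °C
Reagents that add atoms: 2-methylpropanal CC(C)C=O
Why: Vinylogous Mukaiyama–Michael addition through the unhindered γ-CH2 of the dienolate followed by aldol trapping of the titanium enolate at C1 (tandem Michael–aldol); allylic strain with the C8 methyl holds the C7 prenyl pseudo-axial, so the nucleophile should add anti to it and set the C8 quaternary centre.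

Step 6
Reactants: 9 aldol adduct
Product: 10 methyl (E)-4-(2-isobutyryl-1-methyl-3-oxo-6-prenylcyclohexyl)but-2-enoate (drawn as the ring enol; chain on C8 trans to the C7 prenyl)
Conditions: Dess–Martin periodinane, NaHCO3, CH2Cl2, 0 → 25 °C
Reagents that add atoms: none
Why: Dess–Martin oxidation of the β-hydroxy ketone gives the enolised β-diketone, and both epimeric centres of 9 converge.

Step 7
Reactants: 10 β-diketone enoate
Product: 11 2-isobutyryl-3-[(E)-4-hydroxy-4-methylpent-2-en-1-yl]-3-methyl-4-prenylcyclohexan-1-one (enol form)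
Conditions: MeMgBr (5 equiv), CeCl3, THF, −78 → 0 °C; aq. NH4Cl
Reagents that add atoms: methylmagnesium bromide C[Mg]Br
Why: The first equivalent converts the β-diketone into its inert magnesium enolate, and cerium-mediated double 1,2-addition of the Grignard reagent to the enoate then gives the tertiary allylic alcohol with the E alkene retained.

Step 8
Reactants: 11 tertiary allylic alcohol
Product: 12 triethylsilyl ether of 11
Conditions: TESOTf, 2,6-lutidine, CH2Cl2, −78 °C
Reagents that add atoms: triethylsilyl trifluoromethanesulfonate CC[Si](CC)(CC)OS(=O)(=O)C(F)(F)F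
Why: Silyl triflate silylation of the hindered tertiary alcohol; any enol silyl ether formed from the β-diketone is hydrolysed on aqueous work-up.

Step 9
Reactants: 13 methyl oxirane-2-carboxylate (racemic)
Product: 14 methyl 2-hydroxy-5-methylhex-4-enoate (racemic)
Conditions: (2-methylprop-1-en-1-yl)magnesium bromide, CuI (10 mol%), THF, −40 °C
Reagents that add atoms: (2-methylprop-1-en-1-yl)magnesium bromide CC(C)=C[Mg]Br
Why: Copper-catalysed Grignard opening of the glycidic ester at its unsubstituted carbon gives the α-hydroxy ester that will become C2 and C3 with the C3 prenyl group.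

Step 10
Reactants: 14 methyl 2-hydroxy-5-methylhex-4-enoate
Product: 15 methyl 2-[(1H-imidazole-1-carbonyl)oxy]-5-methylhex-4-enoate
Conditions: 1,1'-carbonyldiimidazole, CH2Cl2, 25 °C
Reagents that add atoms: 1,1'-carbonyldiimidazole O=C(n1ccnc1)n1ccnc1
Why: Formation of an imidazole carbamate turns the secondary alcohol into a C-selective alkoxycarbonylating agent that carries the future C9 carbonyl.

Step 11
Reactants: 12 silyl-protected β-diketone; 15 imidazole carbamate
Product: 16 C5-alkoxycarbonylated β-diketone (ester of C9 with the C3 oxygen; epimers at C5 and C3)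
Conditions: LDA (2.3 equiv), THF, −78 → 0 °C; then 15, −78 °C; aq. NH4Cl
Reagents that add atoms: none
Why: Hauser–Harris dianion chemistry: the second deprotonation occurs at the ring CH2 C5 (the isopropyl methine is more hindered), and this more basic carbanion attacks the acyl imidazole much faster than the methyl ester.

Step 12
Reactants: 16 tricarbonyl compound
Product: 17 C5-prenylated keto diester (C5 prenyl trans to the C7 prenyl and C9 ester cis to it; epimers at C3)
Conditions: NaH (2.1 equiv), THF, 0 °C; then prenyl bromide, 0 → 25 °C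
Reagents that add atoms: 1-bromo-3-methylbut-2-ene CC(C)=CCBr
Why: The dianion alkylates at its more basic β-keto ester carbon C5, and axial attack on the half-chair with the C7 prenyl equatorial should place the new prenyl group trans to it, which fixes the C5 quaternary centre (the C5 epimer, if formed, is removed by chromatography).

Step 13
Reactants: 17 methyl ester
Product: 18 carboxylic acid (free C2 carboxyl)
Conditions: Me3SnOH, ClCH2CH2Cl, 70 °C; aq. KHSO4
Reagents that add atoms: trimethyltin hydroxide C[Sn](C)(C)O
Why: Trimethyltin hydroxide cleaves the unhindered, α-acyloxy-activated methyl ester and should leave the neopentyl-type C9 ester, the silyl ether and the β-diketone intact.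

Step 14
Reactants: 18 carboxylic acid
Product: 22 O-triethylsilyl derivative of alcohol 23 (ring-expanded bicyclic keto lactone), via acid chloride 19 (not isolated), via acyloxyketene 20 (not isolated), via cyclobutanone aldolate 21 (not isolated)
Conditions: 1-chloro-N,N,2-trimethylprop-1-en-1-amine, CH2Cl2, 0 °C; then slow addition to MgBr2·OEt2, i-Pr2NEt, CH2Cl2 (0.002 M), 0 → 25 °C; aq. citric acid
Reagents that add atoms: none
Why: Proposed new method: the acid chloride loses HCl to give acyloxyketene 20, whose carbonyl carbon C2 is attacked by C1 of the magnesium-chelated β-diketonate, and the ketene-derived enolate carbon C3, held beside the ring ketone by the C9 ester tether, adds to C4 to give cyclobutanone alkoxide 21, which opens by retro-aldol cleavage of C1–C4 because C1 departs as a β-diketonate, so that the C2–C3 unit is inserted into the C1–C4 bond. The closest known reaction types are the ketene/silyl enol ether [2+2]–retro-aldol two-carbon ring expansion, the acyl-alkylation of β-dicarbonyl compounds by σ-insertion of arynes and alkynes, the de Mayo reaction and soft-enolisation C-acylation. The γ-lactone closes as a 5-exo-trig aldol addition (4-exo-trig for the transient cyclobutane), and the eight-membered ring is not closed directly but arises by two-carbon expansion of the cyclohexanone. C3 is controlled by the tether, since the lactone can only be cis-fused on the face of the C5 carboxyl group, which puts the C3 prenyl cis to the C5 prenyl whatever the C3 configuration of 18; C1 is set by thermodynamic protonation of the β-diketonate. The step needs C- instead of O-acylation at C1 (magnesium chelation of both diketone oxygens, and reversibility of O-acylation) and attack of the C3 enolate on C4 instead of the isobutyryl carbonyl or its own acyl group, which the five-membered ring being formed and the strain-releasing, irreversible fragmentation should secure.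

Step 15
Reactants: 22 silyl ether
Product: 24 target hydroperoxide CNP0545483.1, via tertiary alcohol 23 (not isolated)
Conditions: H2O2 (50% aq., large excess), TsOH·H2O (cat.), THF, 0 °C
Reagents that add atoms: hydrogen peroxide OO
Why: Acid removes the silyl group, and acid-catalysed perhydrolysis (SN1) of the tertiary allylic alcohol should capture the allyl cation at its tertiary terminus in its transoid form, which gives the tertiary hydroperoxide with the E alkene.

Compound list
1 | 5-methylhex-4-enal | CC(C)=CCCC=O | starting material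
2 | but-3-en-2-one | CC(=O)C=C | starting material
3 | (R)-2-prenyl-5-oxohexanal | CC(C)=CC[C@H](C=O)CCC(C)=O | intermediate
4 | (R)-4-prenylcyclohex-2-en-1-one | CC(C)=CC[C@H]1CCC(=O)C=C1 | intermediate
5 | trans-3-methyl-4-prenyl-1-(trimethylsilyloxy)cyclohex-1-ene (C7 as in 4) | CC(C)=CC[C@H]1CCC(O[Si](C)(C)C)=C[C@@H]1C | intermediate
6 | (R)-3-methyl-4-prenylcyclohex-2-en-1-one | CC(C)=CC[C@H]1CCC(=O)C=C1C | intermediate
7 | methyl (E)-but-2-enoate | C/C=C/C(=O)OC | starting material
8 | 1-(tert-butyldimethylsilyloxy)-1-methoxybuta-1,3-diene (ketene acetal geometry not relevant) | C=CC=C(OC)O[Si](C)(C)C(C)(C)C | intermediate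
9 | 2-(1-hydroxy-2-methylpropyl)-3-[(E)-4-methoxy-4-oxobut-2-en-1-yl]-3-methyl-4-prenylcyclohexan-1-one (C7 R; chain on C8 trans to C7 prenyl; epimers at C1 and carbinol carbon) | CC(C)=CC[C@H]1CCC(=O)C(C(O)C(C)C)[C@]1(C)C/C=C/C(=O)OC | intermediate
10 | methyl (E)-4-(2-isobutyryl-1-methyl-3-oxo-6-prenylcyclohexyl)but-2-enoate, ring enol form (stereocentres C7 and C8 as in 9) | CC(C)=CC[C@H]1CCC(O)=C(C(=O)C(C)C)[C@]1(C)C/C=C/C(=O)OC | intermediate
11 | 2-isobutyryl-3-[(E)-4-hydroxy-4-methylpent-2-en-1-yl]-3-methyl-4-prenylcyclohexan-1-one, enol form | CC(C)=CC[C@H]1CCC(O)=C(C(=O)C(C)C)[C@]1(C)C/C=C/C(C)(C)O | intermediate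
12 | triethylsilyl ether of 11 | CC(C)=CC[C@H]1CCC(O)=C(C(=O)C(C)C)[C@]1(C)C/C=C/C(C)(C)O[Si](CC)(CC)CC | intermediate
13 | methyl oxirane-2-carboxylate (racemic) | COC(=O)C1CO1 | starting material
14 | methyl 2-hydroxy-5-methylhex-4-enoate (racemic) | COC(=O)C(O)CC=C(C)C | intermediate
15 | methyl 2-[(1H-imidazole-1-carbonyl)oxy]-5-methylhex-4-enoate (racemic) | COC(=O)C(CC=C(C)C)OC(=O)n1ccnc1 | intermediate
16 | 12 carrying at C5 the group C(=O)O–CH(prenyl)CO2CH3 (epimers at C5 and C3) | CC(C)=CC[C@H]1CC(C(=O)OC(CC=C(C)C)C(=O)OC)C(O)=C(C(=O)C(C)C)[C@]1(C)C/C=C/C(C)(C)O[Si](CC)(CC)CC | intermediate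
17 | 16 prenylated at C5 (C5 prenyl trans to C7 prenyl; C9 ester cis to it; epimers at C3) | CC(C)=CC[C@H]1C[C@@](CC=C(C)C)(C(=O)OC(CC=C(C)C)C(=O)OC)C(O)=C(C(=O)C(C)C)[C@]1(C)C/C=C/C(C)(C)O[Si](CC)(CC)CC | intermediate
18 | carboxylic acid from 17 (free C2 carboxyl) | CC(C)=CC[C@H]1C[C@@](CC=C(C)C)(C(=O)OC(CC=C(C)C)C(=O)O)C(O)=C(C(=O)C(C)C)[C@]1(C)C/C=C/C(C)(C)O[Si](CC)(CC)CC | intermediate
19 | acid chloride of 18 | CC(C)=CC[C@H]1C[C@@](CC=C(C)C)(C(=O)OC(CC=C(C)C)C(Cl)=O)C(O)=C(C(=O)C(C)C)[C@]1(C)C/C=C/C(C)(C)O[Si](CC)(CC)CC | intermediate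
20 | acyloxyketene (C3=C2=O) from 19 | CC(C)=CC[C@H]1C[C@@](CC=C(C)C)(C(=O)OC(CC=C(C)C)=C=O)C(O)=C(C(=O)C(C)C)[C@]1(C)C/C=C/C(C)(C)O[Si](CC)(CC)CC | intermediate
21 | cyclobutanone aldolate, shown as the free C4 alcohol (cyclobutane C1–C2–C3–C4 cis-fused to the cyclohexane and to the γ-lactone) | CC(C)=CC[C@H]1C[C@](CC=C(C)C)([C@@]45O)C(=O)O[C@@]4(CC=C(C)C)C(=O)[C@@]5(C(=O)C(C)C)[C@]1(C)C/C=C/C(C)(C)O[Si](CC)(CC)CC | intermediate
22 | O-triethylsilyl derivative of 23 (ring-expanded bicyclic keto lactone) | CC(C)=CC[C@H]1C[C@@]2(CC=C(C)C)C(=O)O[C@@](CC=C(C)C)(C(=O)[C@@H](C(=O)C(C)C)[C@]1(C)C/C=C/C(C)(C)O[Si](CC)(CC)CC)C2=O | intermediate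
23 | tertiary allylic alcohol corresponding to the target (OH in place of OOH) | CC(C)=CC[C@H]1C[C@@]2(CC=C(C)C)C(=O)O[C@@](CC=C(C)C)(C(=O)[C@@H](C(=O)C(C)C)[C@]1(C)C/C=C/C(C)(C)O)C2=O | intermediate
24 | CNP0545483.1 | CC(C)=CC[C@H]1C[C@@]2(CC=C(C)C)C(=O)O[C@@](CC=C(C)C)(C(=O)[C@@H](C(=O)C(C)C)[C@]1(C)C/C=C/C(C)(C)OO)C2=O | target

Total step count: 15. Longest linear sequence: 12 steps (steps 1, 2, 3, 5, 6, 7, 8, 11, 12, 13, 14, 15).

Steps most likely to fail

Step 14. O-acylation of the diketonate to a cyclic enol ester, or transfer of the isobutyryl group instead of the ring acyl group to C3, may divert the cascade. The fallback uses known chemistry: a thermal ketene–silyl enol ether [2+2] cycloaddition followed by a fluoride-triggered retro-aldol. It sets out from 18. Silylation (TBSOTf, Et3N, CH2Cl2) should give the silyl ester and ring silyl enol ether, bis-silyl compound F1. Oxalyl chloride with catalytic DMF converts the silyl ester under neutral conditions into the acid chloride F2. Et3N in toluene at 80 °C and high dilution generates the ketene F3. Its [2+2] cycloaddition to the enol ether double bond, with the ketene carbonyl carbon bonding to the nucleophilic C1 and the α-carbon to the oxygen-bearing C4, gives the siloxycyclobutanone F4. TBAF buffered with AcOH then removes both silyl groups and releases the C4 alkoxide, which fragments to the β-diketone. The fallback comes back to the route at 23, which is converted into 24 under the conditions of step 15.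

Step 5. Addition at the hindered β-carbon may be too slow, and the dienolate may react through its α-carbon or as a diene. The fallback builds the chain in two stages and sets out from 6. A Mukaiyama–Michael addition of the smaller, more nucleophilic 1-(tert-butyldimethylsilyloxy)-1-methoxyethene (TiCl4, −78 °C), with the same aldol trapping by 2-methylpropanal, should give the hydroxy keto ester F5. Dess–Martin oxidation gives the β-diketone ester F6. After conversion into its sodium enolate (NaH), DIBAL-H at −78 °C reduces the ester to the aldehyde F7. Wittig olefination with methyl (triphenylphosphoranylidene)acetate installs the E enoate, and the fallback comes back to the route at 10.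

Step 15. Allylic transposition during capture of the cation, and acid-promoted cyclisation of prenyl groups onto the enolisable diketone, may compete. The fallback avoids protic acid and sets out from 22. HF·pyridine in THF removes the silyl group to give 23. PBr3 with pyridine in Et2O at −30 °C converts it, with allylic transposition, into the secondary allylic bromide F8. Silver trifluoroacetate with anhydrous ethereal H2O2 at −20 °C ionises the bromide, and the allyl cation is captured at its tertiary terminus. The fallback comes back to the route at 24.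

Further compounds
F1 | step 14 | tert-butyldimethylsilyl ester and ring tert-butyldimethylsilyl enol ether of 18 | CC(C)=CC[C@H]1C[C@@](CC=C(C)C)(C(=O)OC(CC=C(C)C)C(=O)O[Si](C)(C)C(C)(C)C)C(O[Si](C)(C)C(C)(C)C)=C(C(=O)C(C)C)[C@]1(C)C/C=C/C(C)(C)O[Si](CC)(CC)CC
F2 | step 14 | acid chloride of the ring silyl enol ether | CC(C)=CC[C@H]1C[C@@](CC=C(C)C)(C(=O)OC(CC=C(C)C)C(Cl)=O)C(O[Si](C)(C)C(C)(C)C)=C(C(=O)C(C)C)[C@]1(C)C/C=C/C(C)(C)O[Si](CC)(CC)CC
F3 | step 14 | acyloxyketene of the ring silyl enol ether | CC(C)=CC[C@H]1C[C@@](CC=C(C)C)(C(=O)OC(CC=C(C)C)=C=O)C(O[Si](C)(C)C(C)(C)C)=C(C(=O)C(C)C)[C@]1(C)C/C=C/C(C)(C)O[Si](CC)(CC)CC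
F4 | step 14 | C4 tert-butyldimethylsilyl ether of cyclobutanone 21 | CC(C)=CC[C@H]1C[C@](CC=C(C)C)([C@@]45O[Si](C)(C)C(C)(C)C)C(=O)O[C@@]4(CC=C(C)C)C(=O)[C@@]5(C(=O)C(C)C)[C@]1(C)C/C=C/C(C)(C)O[Si](CC)(CC)CC
F5 | step 5 | methyl 2-[2-(1-hydroxy-2-methylpropyl)-1-methyl-3-oxo-6-prenylcyclohexyl]acetate (C7 and C8 as in 9; epimers at C1 and carbinol carbon) | CC(C)=CC[C@H]1CCC(=O)C(C(O)C(C)C)[C@]1(C)CC(=O)OC
F6 | step 5 | methyl 2-(2-isobutyryl-1-methyl-3-oxo-6-prenylcyclohexyl)acetate, enol form | CC(C)=CC[C@H]1CCC(O)=C(C(=O)C(C)C)[C@]1(C)CC(=O)OC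
F7 | step 5 | 2-(2-isobutyryl-1-methyl-3-oxo-6-prenylcyclohexyl)acetaldehyde, enol form | CC(C)=CC[C@H]1CCC(O)=C(C(=O)C(C)C)[C@]1(C)CC=O
F8 | step 15 | secondary allylic bromide from 23 (side chain CH2–CHBr–CH=C(CH3)2; epimers at the bromide carbon) | CC(C)=CC[C@H]1C[C@@]2(CC=C(C)C)C(=O)O[C@@](CC=C(C)C)(C(=O)[C@@H](C(=O)C(C)C)[C@]1(C)CC(Br)C=C(C)C)C2=O
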